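**Plan**

- The acid chain is cut at the sp–sp bond C6–C7 of the diyne (Cadiot–Chodkiewicz coupling) and at the sp–sp3 bond C8–C9 (acetylide alkylation), which leaves a 2-(15-functionalised pentadecyl)furan and hex-5-ynoic acid.
- The furan carries its only substituent at C2 and hydrogen at C3, C4 and C5. Its C3=C4 bond is therefore cut by ring-closing metathesis into two vinyl groups on either side of the ring oxygen O1, one on a carbinol carbon (future C2) and one on a methoxy acetal carbon (future C5).
- The O1–C5 acetal bond goes back to an allylic alcohol and methoxyallene, and the allylic alcohol to hexadecanolide (furan C2 plus chain carbons C9–C23) and vinylmagnesium bromide.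
- Forward: lactone, hydroxy aldehyde, vinyl carbinol, primary pivalate, mixed acetal, metathesis and aromatisation to the furan (the only ring), alcohol, bromide, terminal alkyne, diyne acid. The bromoalkyne partner comes in one step from hex-5-ynoic acid.
- The target has no stereocentre. The carbinol and acetal centres of the intermediates are formed without control and both vanish when the ring becomes aromatic.

Key step: step 5

Remark: because the target is achiral, every intermediate that has a stereocentre is carried as a racemate or as a diastereomer mixture.

**Route**

Step 1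
Reactants: 1 hexadecanolide (oxacycloheptadecan-2-one)
Product: 3 16-hydroxyhexadecanal, via oxacycloheptadecan-2-ol 2 (not isolated)
Conditions: i-Bu2AlH (1.1 equiv), CH2Cl2, −78 °C; aq. KNaC4H4O6 work-up; used crude
Reagents that add atoms: none
Why: Partial reduction of a lactone with i-Bu2AlH at −78 °C stops at the aluminium hemiacetal, and on hydrolysis the 17-membered lactol 2 opens to the unstrained ω-hydroxy aldehyde, the usual outcome for macrocyclic lactones.

Step 2
Reactants: 3 16-hydroxyhexadecanal; 4 vinylmagnesium bromide
Product: 5 octadec-17-ene-1,16-diol (racemic)
Conditions: CH2=CHMgBr (2.5 equiv), THF, −78 to 0 °C (aldehyde added to the Grignard reagent); aq. NH4Cl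
Reagents that add atoms: none
Why: Grignard 1,2-addition to the aldehyde, after the first equivalent has deprotonated the hydroxyl, should give the secondary allylic alcohol; the new carbinol centre forms without control, which is harmless because it becomes furan C2.

Step 3
Reactants: 5 octadec-17-ene-1,16-diol
Product: 6 16-hydroxyoctadec-17-en-1-yl pivalate (racemic)
Conditions: PivCl (1.05 equiv), pyridine, CH2Cl2, 0 °C
Reagents that add atoms: pivaloyl chloride, CC(C)(C)C(=O)Cl
Why: Sterically controlled selective acylation, in which the bulky acid chloride esterifies the unhindered primary hydroxyl much faster than the secondary allylic one, should give the robust ester that survives amine base, ruthenium carbene and catalytic acid.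

Step 4
Reactants: 6 16-hydroxyoctadec-17-en-1-yl pivalate; 7 methoxyallene
Product: 8 16-[(1-methoxyprop-2-en-1-yl)oxy]octadec-17-en-1-yl pivalate (mixture of diastereomers)
Conditions: methoxyallene (3 equiv), Pd(OAc)2 (5 mol%), dppp (7.5 mol%), Et3N (1.5 equiv), MeCN, rt; chromatography on Et3N-treated SiO2
Reagents that add atoms: none
Why: Palladium-catalysed hydroalkoxylation of an alkoxyallene, in which zerovalent palladium (formed in situ from Pd(OAc)2 and 1,3-bis(diphenylphosphino)propane) and the alcohol hydropalladate methoxyallene to a methoxy-substituted π-allyl complex that the alkoxide captures at the oxygen-bearing terminus, should give the branched mixed acetal with a terminal vinyl group; the new acetal centre is uncontrolled and is erased in step 5.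

Step 5
Reactants: 8 16-[(1-methoxyprop-2-en-1-yl)oxy]octadec-17-en-1-yl pivalate
Product: 10 15-(furan-2-yl)pentadecyl pivalate, via 15-(5-methoxy-2,5-dihydrofuran-2-yl)pentadecyl pivalate 9 (not isolated)
Conditions: second-generation Grubbs catalyst RuCl2(=CHPh)(PCy3)(H2IMes) (3 mol%), CH2Cl2 (0.01 M), 40 °C; then CF3CO2H (10 mol%), rt; Et3N quench
Reagents that add atoms: none
Why: Ring-closing metathesis followed by acid-promoted elimination, the known route from allyl 1-alkoxyallyl ethers to furans: the ruthenium benzylidene exchanges with one terminal vinyl group, the new alkylidene undergoes [2+2] cycloaddition with the second vinyl group, and cycloreversion of the ruthenacyclobutane releases ethene and forms the C3=C4 bond of dihydrofuran 9. The single ring, the five-membered oxacycle, thus closes by metathesis of the two ends of a 4-oxahepta-1,6-diene unit, a closure that is fast for this ring size and becomes irreversible once ethene escapes. CF3CO2H then ionises the allylic acetal of 9 to a ring oxocarbenium ion, which loses the proton on the chain-bearing ring carbon, so that methanol is expelled and the aromatic furan results. No stereocentre is created, and the carbinol and acetal centres of 8 both become sp2 carbons, so all diastereomers converge on 10. The only selectivity required is ring closure over intermolecular metathesis, and it is secured by the 1,6-relationship of two unhindered monosubstituted alkenes, by the 0.01 M dilution and by the absence of any other alkene or alkyne in 8. The pivalate is inert to the ruthenium carbene and to catalytic acid, and the acid is neutralised before concentration to protect the 2-alkylfuran.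

Step 6
Reactants: 10 15-(furan-2-yl)pentadecyl pivalate
Product: 11 15-(furan-2-yl)pentadecan-1-ol
Conditions: LiAlH4 (1 equiv), THF, 0 °C to rt; H2O, aq. NaOH, H2O
Reagents that add atoms: none
Why: Hydride reduction of the ester should free the primary alcohol under basic conditions that leave the acid-sensitive furan untouched.

Step 7
Reactants: 11 15-(furan-2-yl)pentadecan-1-ol
Product: 12 2-(15-bromopentadecyl)furan
Conditions: CBr4 (1.3 equiv), PPh3 (1.4 equiv), CH2Cl2, 0 °C to rt
Reagents that add atoms: carbon tetrabromide, BrC(Br)(Br)Br
Why: In the Appel reaction the alkoxyphosphonium ion formed from PPh3 and CBr4 is displaced by bromide in an SN2 step under essentially neutral, non-oxidising conditions that a 2-alkylfuran tolerates.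

Step 8
Reactants: 12 2-(15-bromopentadecyl)furan; 13 lithium acetylide–ethylenediamine complex
Product: 14 2-(heptadec-16-yn-1-yl)furan
Conditions: LiC≡CH·H2NCH2CH2NH2 (2 equiv), DMSO/THF, 10 °C to rt
Reagents that add atoms: none
Why: SN2 alkylation of lithium acetylide by a primary bromide in a dipolar aprotic medium is the standard two-carbon extension to a terminal alkyne, and the acetylide is far too weak a base to metalate the furan.

Step 9
Reactants: 15 hex-5-ynoic acid
Product: 16 6-bromohex-5-ynoic acid
Conditions: NBS (1.1 equiv), AgNO3 (10 mol%), acetone, rt, dark
Reagents that add atoms: N-bromosuccinimide, O=C1CCC(=O)N1Br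
Why: Silver-catalysed electrophilic bromination of the terminal alkyne C–H, through the silver acetylide, tolerates the free carboxylic acid and should give the 1-bromoalkyne.

Step 10
Reactants: 14 2-(heptadec-16-yn-1-yl)furan; 16 6-bromohex-5-ynoic acid
Product: 17 23-(furan-2-yl)tricosa-5,7-diynoic acid (target)
Conditions: CuCl (10 mol%), NH2OH·HCl (0.3 equiv), EtNH2 (70% aq.), MeOH/THF, 0 °C to rt, slow addition of 16 (1.2 equiv), dark; then cold aq. citric acid
Reagents that add atoms: none
Why: In the Cadiot–Chodkiewicz coupling the copper acetylide of 14, formed by monovalent copper and the amine, couples with the 1-bromoalkyne to form the C6–C7 bond of the unsymmetrical 1,3-diyne, while hydroxylamine keeps the copper reduced and so suppresses oxidative homocoupling; the acid travels as its ammonium carboxylate and is released by mild acidification.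

**Compound list**

1 | hexadecanolide (oxacycloheptadecan-2-one) | O=C1CCCCCCCCCCCCCCCO1 | starting material
2 | oxacycloheptadecan-2-ol (lactol, opens on work-up) | OC1CCCCCCCCCCCCCCCO1 | intermediate
3 | 16-hydroxyhexadecanal | O=CCCCCCCCCCCCCCCCO | intermediate
4 | vinylmagnesium bromide | C=C[Mg]Br | starting material
5 | octadec-17-ene-1,16-diol (racemic) | C=CC(O)CCCCCCCCCCCCCCCO | intermediate
6 | 16-hydroxyoctadec-17-en-1-yl pivalate (racemic) | C=CC(O)CCCCCCCCCCCCCCCOC(=O)C(C)(C)C | intermediate
7 | methoxyallene (1-methoxypropa-1,2-diene) | COC=C=C | starting material
8 | 16-[(1-methoxyprop-2-en-1-yl)oxy]octadec-17-en-1-yl pivalate (diastereomer mixture) | C=CC(OC(OC)C=C)CCCCCCCCCCCCCCCOC(=O)C(C)(C)C | intermediate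
9 | 15-(5-methoxy-2,5-dihydrofuran-2-yl)pentadecyl pivalate (diastereomer mixture) | COC1C=CC(CCCCCCCCCCCCCCCOC(=O)C(C)(C)C)O1 | intermediate
10 | 15-(furan-2-yl)pentadecyl pivalate | CC(C)(C)C(=O)OCCCCCCCCCCCCCCCc1ccco1 | intermediate
11 | 15-(furan-2-yl)pentadecan-1-ol | OCCCCCCCCCCCCCCCc1ccco1 | intermediate
12 | 2-(15-bromopentadecyl)furan | BrCCCCCCCCCCCCCCCc1ccco1 | intermediate
13 | lithium acetylide–ethylenediamine complex | [Li+].[C-]#C.NCCN | starting material
14 | 2-(heptadec-16-yn-1-yl)furan | C#CCCCCCCCCCCCCCCCc1ccco1 | intermediate
15 | hex-5-ynoic acid | C#CCCCC(=O)O | starting material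
16 | 6-bromohex-5-ynoic acid | OC(=O)CCCC#CBr | intermediate
17 | 23-(furan-2-yl)tricosa-5,7-diynoic acid | O=C(O)CCCC#CC#CCCCCCCCCCCCCCCCc1ccco1 | target

**Step count**

Total steps: 10 (step 9 prepares the bromoalkyne partner).
Longest linear sequence: 9 steps (steps 1–8 and 10, from hexadecanolide 1).

**Steps most likely to fail**

Step 5. Intermolecular metathesis to dimers and oligomers may compete with ring closure, ruthenium hydride species may shift the terminal double bonds, and the acid may hydrolyse uncyclised acetal or polymerise the furan. The fallback keeps the C3–C4 metathesis bond but moves to the lactone oxidation level; it sets out from 6 and comes back at 10. Alcohol 6 is acylated with acryloyl chloride and Et3N in CH2Cl2 at 0 °C to give the acrylate 16-(acryloyloxy)octadec-17-en-1-yl pivalate F1. Ring-closing metathesis with the second-generation Grubbs catalyst RuCl2(=CHPh)(PCy3)(H2IMes) in refluxing CH2Cl2 should give the butenolide 15-(5-oxo-2,5-dihydrofuran-2-yl)pentadecyl pivalate F2. Reduction with i-Bu2AlH (1.1 equiv) at −78 °C gives the lactol 15-(5-hydroxy-2,5-dihydrofuran-2-yl)pentadecyl pivalate F3, which loses water on mildly acidic work-up to give furan 10. Any pivalate cleaved at the same time simply arrives as 11, the next compound of the route.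

Step 4. Capture of the π-allylpalladium intermediate by the hindered secondary allylic alcohol may be slow, methoxyallene may oligomerise instead, and the mixed acetal may hydrolyse during isolation. The fallback replaces the palladium-catalysed addition by acid-catalysed acetal exchange; it sets out from 6 and comes back at 10. Alcohol 6 is heated with excess 3,3-diethoxyprop-1-ene (acrolein diethyl acetal) and catalytic pyridinium p-toluenesulfonate in toluene under reduced pressure to remove ethanol, giving the ethyl acetal 16-[(1-ethoxyprop-2-en-1-yl)oxy]octadec-17-en-1-yl pivalate F4. Under the conditions of step 5 this should close to 15-(5-ethoxy-2,5-dihydrofuran-2-yl)pentadecyl pivalate F5, and elimination of ethanol then gives 10.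

Step 10. Oxidative homocoupling of either alkyne and halogen–copper exchange between the partners may erode the cross-coupling, made worse by poor mixing of the lipophilic alkyne with the aqueous amine phase. The fallback reverses the roles of the partners and uses a homogeneous organic medium; it sets out from 14 and comes back at 17. Alkyne 14 is deprotonated with n-BuLi (1.0 equiv, THF, −78 °C; the alkyne C–H is far more acidic than the furan C–H) and quenched with I2 to give 2-(17-iodoheptadec-16-yn-1-yl)furan F6. N-Bromosuccinimide is avoided here because it would brominate the furan. Iodoalkyne F6 is then coupled with an excess of the inexpensive hex-5-ynoic acid 15 under copper catalysis (copper monoiodide CuI, 10 mol%, pyrrolidine, rt), and acidification gives 17. The homodimer of the excess acid is a diacid, which should be separable from the monoacid 17.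

**Further compounds**

F1 | step 5 | 16-(acryloyloxy)octadec-17-en-1-yl pivalate (racemic) | C=CC(=O)OC(C=C)CCCCCCCCCCCCCCCOC(=O)C(C)(C)C
F2 | step 5 | 15-(5-oxo-2,5-dihydrofuran-2-yl)pentadecyl pivalate (racemic) | O=C1C=CC(CCCCCCCCCCCCCCCOC(=O)C(C)(C)C)O1
F3 | step 5 | 15-(5-hydroxy-2,5-dihydrofuran-2-yl)pentadecyl pivalate (diastereomer mixture) | OC1C=CC(CCCCCCCCCCCCCCCOC(=O)C(C)(C)C)O1
F4 | step 4 | 16-[(1-ethoxyprop-2-en-1-yl)oxy]octadec-17-en-1-yl pivalate (diastereomer mixture) | C=CC(OC(OCC)C=C)CCCCCCCCCCCCCCCOC(=O)C(C)(C)C
F5 | step 4 | 15-(5-ethoxy-2,5-dihydrofuran-2-yl)pentadecyl pivalate (diastereomer mixture) | CCOC1C=CC(CCCCCCCCCCCCCCCOC(=O)C(C)(C)C)O1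
F6 | step 10 | 2-(17-iodoheptadec-16-yn-1-yl)furan | IC#CCCCCCCCCCCCCCCCc1ccco1
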